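(The data were computed with made-up constants, noise included.)

Count turnovers. The flask asked about is the larch run itself, followed so far, so no recipe has to be carried across.

| flask | starting material | second substrate | reagent | free catalyst | temperature | remark | time |
|---|---|---|---|---|---|---|---|
| larch | 14 mM | 7 mM | 16.8 mM | 70 µM | 5 °C | the very flask that is asked about, followed so far |  |
| elm | 14 mM | 7 mM | 16.8 mM | 35 µM | 5 °C | run made earlier |  |
| flask | 14 mM | 7.00 mM | 16.8 mM | 70 µM | 5 °C |  | 10 h |

| run | time / min | target / % |
|---|---|---|
| larch | 150 | 55.1 |
| larch | 300 | 59.4 |
| larch | 480 | 57.1 |
| larch | 600 | 56.6 |
| elm | 8.00 | 18.2 |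
| elm | 15.0 | 23.8 |
| elm | 25.0 | 26.7 |
| elm | 30.0 | 30.7 |

(readings scatter by 1 percentage point)

- midnight: at 10 h add reagent, 100% of the amount charged, then wait 5.0 h
- spring: at 10 h raise the temperature by 10 K, then wait 5.0 h
- winter: change nothing and wait 5.0 h more
- summer: at 10 h add free catalyst, 100% of the amount charged, then wait 5.0 h
- dawn: at 10 h take out 90% of the target then present, then wait 5.0 h

- target, in percent of the starting material first charged, at 10 h
- the option that brings most further target ("none" if no option brings more than 2 percentage points) (midnight / spring / winter / summer / dawn / none)
- target present, with what was taken out counted in, in percent of the starting material first charged, after midnight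
- target present, with what was taken out counted in, in percent of the starting material first charged, after winter

- percentages count the starting material that a species holds: one spent catalyst counts as two
- target taken out counts as made
- steps that have been proposed: starting material + free catalyst <-> catalyst intermediate A; reagent + catalyst intermediate A -> free catalyst + target; second substrate + free catalyst <-> catalyst intermediate B; reagent + catalyst intermediate B -> free catalyst + second product; starting material + catalyst intermediate A -> spent catalyst
- the earlier runs do not show what temperature does; that part of a forecast is a guess
- additions bring no volume worth counting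

Ask first which number you must know well. The clock need not be known closely: from 300 min to 600 min the larch readings go from 59.4% to 56.6%, no rise at a scatter of 1 percentage point. The charges of reagent and second substrate are the same in both runs, so the runs cannot show their effect, but this flask holds them unchanged too. What must be known well is the plateau, so take the mean of the 4 larch readings, 57.0%.

Is that stop the reagent's doing? After the second substrate takes its full share, the reagent leaves a room of 70.0% of the starting material, and the plateau stands below that. So I look to the catalyst, which is 0.500% of the starting material. Dividing the plateau by that share gives the turnover number, the target made per catalyst charged before the turning stops: 114. It is a reading for this recipe, and I do not take it for a constant: the elm run, with half the catalyst, read 123 turns at 30.0 min, more than larch, though that is a single reading with its scatter of 1 point.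

My reckoning for larch is therefore 57.0% now. If the catalyst has stopped, I expect no gain from waiting, reagent or removal, and heat is a guess. A second catalyst charge brings a turn allowance of 57.0%, more than the room still open, so I expect the room to cap it at 13 points.

The forecast gave 57% now, 57% after midnight, 57% after winter, and chose summer: “Only fresh catalyst restarts the reaction”.

The larch flask gives 57.1%, 57.1% after midnight and 57.1% after winter, and the best option is summer.

    starting material + free catalyst ⇌ catalyst intermediate A (K = 32.3 L mol⁻¹, k = 124 L mol⁻¹ s⁻¹, Ea = 38.0 kJ mol⁻¹, ΔH = −63.0 kJ mol⁻¹)
    reagent + catalyst intermediate A → free catalyst + target (k = 60.4 L mol⁻¹ s⁻¹, Ea = 42.0 kJ mol⁻¹)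
    second substrate + free catalyst ⇌ catalyst intermediate B (K = 300 L mol⁻¹, k = 208 L mol⁻¹ s⁻¹, Ea = 41.0 kJ mol⁻¹, ΔH = −20.0 kJ mol⁻¹)
    reagent + catalyst intermediate B → free catalyst + second product (k = 3390 L mol⁻¹ s⁻¹, Ea = 16.0 kJ mol⁻¹)
    starting material + catalyst intermediate A → spent catalyst (k = 0.304 L mol⁻¹ s⁻¹, Ea = 40.0 kJ mol⁻¹)
    (constants at 5 °C)

At 10 h spent catalyst holds >99.9% of the larch catalyst, and summer adds 12 points against the room of 13 points, while midnight adds 0.0052 points. The neighbour charged with 0.17 mM of free catalyst has a catalyst share of 1.21%. Multiplied by the larch turnover number, that reckons to 138% of the starting material, a figure past the charge itself and more than the room, so the same reckoning gives 70.0%. That neighbour reaches 69.9% at 10 h, with 0.114% of its reagent left.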